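## Retrosynthetic overview

1. Ring C is closed last: acid-mediated C11a–O11 bond formation from a 2'-hydroxyisoflavan-4-ol, where C6a dictates the cis fusion.
2. Ring B comes before it: Mitsunobu O5–C6 etherification of a 1,2-diarylpropane-1,3-diol.
3. The key C6a–C11a bond is made by an Evans syn-aldol between ring A aldehyde 5 and ring D arylacetyl oxazolidinone 15; the auxiliary fixes C6a.
4. Both arenes come from one chromene aldehyde 4 (2,4-dihydroxybenzaldehyde + prenal). The ring D piece needs a one-carbon homologation, then Jacobsen epoxidation and hydrogenolysis to set the (3R)-carbinol.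
5. Ring order: the two chromene pyran rings, then the hydroxydihydropyran on ring D, then ring B, then ring C.

Assumption: pterocarpan numbering (O5, C6, C6a, O11, C11a) is used, and the SMILES is read as (6aR,11aR) with a (3R)-carbinol in the dihydropyran on ring D. TIPS = triisopropylsilyl, TBS = tert-butyldimethylsilyl.

## Route

Step 1
Reactants: 1 (2,4-dihydroxybenzaldehyde) + 2 (3-methylbut-2-enal)
Product: 4 5-hydroxy-2,2-dimethyl-2H-chromene-6-carbaldehyde, via ortho-quinone methide 3 (not isolated)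
Conditions: pyridine, 120 °C (sealed tube), 24 h
Reagents that add atoms: none
Why: Knoevenagel-type condensation at C3 of the resorcinol gives ortho-quinone methide 3, which closes by oxa-6π electrocyclisation; the 2-OH is chelated to the aldehyde, so the 4-oxygen closes the pyran and only the angular chromene forms.

Step 2
Reactants: 4 (5-hydroxy-2,2-dimethyl-2H-chromene-6-carbaldehyde)
Product: 5 2,2-dimethyl-5-(prop-2-en-1-yloxy)-2H-chromene-6-carbaldehyde
Conditions: allyl bromide, K2CO3, DMF, 60 °C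
Reagents that add atoms: allyl bromide, C=CCBr
Why: Williamson etherification of the chelated phenol gives an allyl ether that survives the aldol and hydride steps and is later removed under neutral conditions.

Step 3
Reactants: 4 (5-hydroxy-2,2-dimethyl-2H-chromene-6-carbaldehyde)
Product: 6 2,2-dimethyl-5-[(triisopropylsilyl)oxy]-2H-chromene-6-carbaldehyde
Conditions: TIPSOTf, 2,6-lutidine, CH2Cl2, 0 °C → rt
Reagents that add atoms: triisopropylsilyl trifluoromethanesulfonate, CC(C)[Si](C(C)C)(C(C)C)OS(=O)(=O)C(F)(F)F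
Why: O-silylation with the reactive triflate caps the hindered phenol as an aryl TIPS ether that tolerates ylide, dilute acid, chlorite and boron enolate chemistry.

Step 4
Reactants: 6 (2,2-dimethyl-5-[(triisopropylsilyl)oxy]-2H-chromene-6-carbaldehyde)
Product: 7 6-(2-methoxyethenyl)-2,2-dimethyl-5-[(triisopropylsilyl)oxy]-2H-chromene (E/Z mixture)
Conditions: MeOCH2PPh3Cl, KOt-Bu, THF, 0 °C → rt
Reagents that add atoms: (methoxymethyl)triphenylphosphonium chloride, COC[P+](c1ccccc1)(c1ccccc1)c1ccccc1.[Cl-]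
Why: Wittig olefination with the methoxymethylene ylide adds the one carbon needed for the arylacetic acid; the alkene geometry is irrelevant.

Step 5
Reactants: 7 (6-(2-methoxyethenyl)-2,2-dimethyl-5-[(triisopropylsilyl)oxy]-2H-chromene)
Product: 8 {2,2-dimethyl-5-[(triisopropylsilyl)oxy]-2H-chromen-6-yl}acetaldehyde
Conditions: 2 M aq. HCl, THF, 40 °C; used crude
Reagents that add atoms: water, O
Why: acid-catalysed enol ether hydrolysis releases the arylacetaldehyde, while the aryl TIPS ether and the 2,2-dimethylchromene tolerate dilute acid.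

Step 6
Reactants: 8 ({2,2-dimethyl-5-[(triisopropylsilyl)oxy]-2H-chromen-6-yl}acetaldehyde)
Product: 9 {2,2-dimethyl-5-[(triisopropylsilyl)oxy]-2H-chromen-6-yl}acetic acid
Conditions: NaClO2, NaH2PO4, 2-methylbut-2-ene (excess), t-BuOH/H2O, 0 °C → rt
Reagents that add atoms: sodium chlorite, [Na+].[O-]Cl=O
Why: Pinnick oxidation converts the aldehyde to the acid without touching the chromene, because the alkene scavenger removes the hypochlorous acid.

Step 7
Reactants: 9 ({2,2-dimethyl-5-[(triisopropylsilyl)oxy]-2H-chromen-6-yl}acetic acid) + 10 ((4S)-4-benzyl-1,3-oxazolidin-2-one)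
Product: 12 (4S)-4-benzyl-3-({2,2-dimethyl-5-[(triisopropylsilyl)oxy]-2H-chromen-6-yl}acetyl)-1,3-oxazolidin-2-one, via mixed pivalic anhydride 11 (not isolated)
Conditions: PivCl, Et3N, THF, −20 °C; then 10, LiCl, rt
Reagents that add atoms: none
Why: N-acylation through the mixed pivalic anhydride is selective because the auxiliary attacks the less hindered arylacetyl carbonyl.

Step 8
Reactants: 12 ((4S)-4-benzyl-3-({2,2-dimethyl-5-[(triisopropylsilyl)oxy]-2H-chromen-6-yl}acetyl)-1,3-oxazolidin-2-one)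
Product: 13 (4S)-4-benzyl-3-({(3R,4R)-3,4-epoxy-2,2-dimethyl-5-[(triisopropylsilyl)oxy]-3,4-dihydro-2H-chromen-6-yl}acetyl)-1,3-oxazolidin-2-one
Conditions: [(R,R)-N,N'-bis(3,5-di-tert-butylsalicylidene)cyclohexane-1,2-diaminato]manganese chloride (trivalent manganese, 5 mol%), NMO, mCPBA, CH2Cl2, −78 °C
Reagents that add atoms: 3-chloroperoxybenzoic acid, OOC(=O)c1cccc(Cl)c1
Why: Jacobsen–Katsuki epoxidation of the cis-configured 2,2-dimethylchromene; the (R,R)-salen manganese catalyst delivers oxygen to the face that gives the (3R,4R)-epoxide, and the anhydrous low-temperature protocol spares the imide.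

Step 9
Reactants: 13 (the (3R,4R)-epoxide)
Product: 14 (4S)-4-benzyl-3-({(3R)-3-hydroxy-2,2-dimethyl-5-[(triisopropylsilyl)oxy]-3,4-dihydro-2H-chromen-6-yl}acetyl)-1,3-oxazolidin-2-one
Conditions: H2 (1 atm), Pd/C, EtOAc, rt
Reagents that add atoms: none
Why: hydrogenolysis cleaves only the benzylic C4–O bond of the epoxide, so the C3–O bond and its (3R) configuration stay untouched.

Step 10
Reactants: 14 (the (3R)-chromanol imide)
Product: 15 (4S)-4-benzyl-3-({(3R)-3-[(tert-butyldimethylsilyl)oxy]-2,2-dimethyl-5-[(triisopropylsilyl)oxy]-3,4-dihydro-2H-chromen-6-yl}acetyl)-1,3-oxazolidin-2-one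
Conditions: TBSOTf, 2,6-lutidine, CH2Cl2, −78 → 0 °C
Reagents that add atoms: tert-butyldimethylsilyl trifluoromethanesulfonate, CC(C)(C)[Si](C)(C)OS(=O)(=O)C(F)(F)F
Why: O-silylation with the triflate protects the hindered secondary alcohol next to the gem-dimethyl carbon so that it cannot consume the boron reagent or compete in the Mitsunobu step.

Step 11
Reactants: 15 (ring D imide) + 5 (2,2-dimethyl-5-(prop-2-en-1-yloxy)-2H-chromene-6-carbaldehyde)
Product: 18 (4S)-4-benzyl-3-[(2S,3S)-2-{(3R)-3-[(tert-butyldimethylsilyl)oxy]-2,2-dimethyl-5-[(triisopropylsilyl)oxy]-3,4-dihydro-2H-chromen-6-yl}-3-hydroxy-3-[2,2-dimethyl-5-(prop-2-en-1-yloxy)-2H-chromen-6-yl]propanoyl]-1,3-oxazolidin-2-one, via dibutylboron Z-enolate 16 (not isolated), via dibutylboron aldolate 17 (not isolated)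
Conditions: n-Bu2BOTf, i-Pr2NEt, CH2Cl2, 0 °C; then 5, −78 → 0 °C; then pH 7 buffer, MeOH, 30% H2O2, 0 °C
Reagents that add atoms: none
Why: Evans syn-aldol: the Z-boron enolate adds to the aldehyde through a Zimmerman–Traxler chair on the face away from the benzyl group of the (S)-auxiliary, which sets the α-aryl carbon (the future C6a, R in the target) and the syn carbinol as (2S,3S).

Step 12
Reactants: 18 (Evans syn-aldol adduct)
Product: 19 (1S,2R)-2-{(3R)-3-[(tert-butyldimethylsilyl)oxy]-2,2-dimethyl-5-[(triisopropylsilyl)oxy]-3,4-dihydro-2H-chromen-6-yl}-1-[2,2-dimethyl-5-(prop-2-en-1-yloxy)-2H-chromen-6-yl]propane-1,3-diol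
Conditions: LiBH4, MeOH (1 equiv), THF, 0 °C
Reagents that add atoms: none
Why: reductive cleavage of the N-acyl oxazolidinone by borohydride gives the primary alcohol quickly at 0 °C, before retro-aldol or epimerisation of the α-aryl centre can compete (the descriptor changes to 2R only through CIP priorities).

Step 13
Reactants: 19 (allyl-protected diol)
Product: 20 (1S,2R)-2-{(3R)-3-[(tert-butyldimethylsilyl)oxy]-2,2-dimethyl-5-[(triisopropylsilyl)oxy]-3,4-dihydro-2H-chromen-6-yl}-1-(5-hydroxy-2,2-dimethyl-2H-chromen-6-yl)propane-1,3-diol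
Conditions: Pd(PPh3)4 (5 mol%), morpholine, THF, rt; used at once
Reagents that add atoms: none
Why: Tsuji–Trost deallylation with zerovalent palladium transfers the allyl group to morpholine under neutral conditions, which leaves the acid-sensitive benzylic alcohol, the chromene and both silyl ethers intact.

Step 14
Reactants: 20 (phenol triol)
Product: 21 (3R,4S)-3-{(3R)-3-[(tert-butyldimethylsilyl)oxy]-2,2-dimethyl-5-[(triisopropylsilyl)oxy]-3,4-dihydro-2H-chromen-6-yl}-8,8-dimethyl-3,4-dihydro-2H,8H-pyrano[2,3-f]chromen-4-ol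
Conditions: PPh3, DIAD, THF (0.01 M), 0 °C → rt
Reagents that add atoms: none
Why: intramolecular Mitsunobu etherification: the primary alcohol is activated faster than the hindered benzylic one and the only free phenol closes the six-membered ring B at a non-stereogenic carbon, so both stereocentres are carried over unchanged (trans-isoflavan-4-ol).

Step 15
Reactants: 21 (bis-silylated trans-isoflavan-4-ol)
Product: 22 (3R,4S)-3-[(3R)-3,5-dihydroxy-2,2-dimethyl-3,4-dihydro-2H-chromen-6-yl]-8,8-dimethyl-3,4-dihydro-2H,8H-pyrano[2,3-f]chromen-4-ol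
Conditions: TBAF, THF, rt → 45 °C
Reagents that add atoms: none
Why: fluoride-mediated desilylation removes the aryl TIPS and the secondary TBS ether together, and nothing cyclises or epimerises under these basic conditions.

Step 16
Reactants: 22 (2'-hydroxyisoflavan-4-ol triol)
Product: 23 (6aR,11aR)-pterocarpan target CNP0126417.1
Conditions: p-TsOH·H2O (10 mol%), 4 Å MS, CH2Cl2, 0 °C → rt
Reagents that add atoms: none
Why: intramolecular SN1 etherification: acid ionises the 4-hydroxyl to a cation stabilised by the para oxygen of ring A and the 2'-phenol traps it to close ring C; only the cis-fused ring is accessible, so C6a (R) fixes C11a as R whatever the carbinol configuration was.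

## Compound list

1 | 2,4-dihydroxybenzaldehyde | O=Cc1ccc(O)cc1O | starting material
2 | 3-methylbut-2-enal (prenal) | CC(C)=CC=O | starting material
3 | 2-hydroxy-3-(3-methylbut-2-en-1-ylidene)-4-oxocyclohexa-1,5-diene-1-carbaldehyde (ortho-quinone methide) | O=CC1=C(O)C(=CC=C(C)C)C(=O)C=C1 | intermediate
4 | 5-hydroxy-2,2-dimethyl-2H-chromene-6-carbaldehyde | CC1(C)C=Cc2c(O1)ccc(C=O)c2O | intermediate
5 | 2,2-dimethyl-5-(prop-2-en-1-yloxy)-2H-chromene-6-carbaldehyde (ring A aldehyde) | CC1(C)C=Cc2c(O1)ccc(C=O)c2OCC=C | intermediate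
6 | 2,2-dimethyl-5-[(triisopropylsilyl)oxy]-2H-chromene-6-carbaldehyde | CC1(C)C=Cc2c(O1)ccc(C=O)c2O[Si](C(C)C)(C(C)C)C(C)C | intermediate
7 | 6-(2-methoxyethenyl)-2,2-dimethyl-5-[(triisopropylsilyl)oxy]-2H-chromene (E/Z mixture) | COC=Cc1ccc2c(C=CC(C)(C)O2)c1O[Si](C(C)C)(C(C)C)C(C)C | intermediate
8 | {2,2-dimethyl-5-[(triisopropylsilyl)oxy]-2H-chromen-6-yl}acetaldehyde | O=CCc1ccc2c(C=CC(C)(C)O2)c1O[Si](C(C)C)(C(C)C)C(C)C | intermediate
9 | {2,2-dimethyl-5-[(triisopropylsilyl)oxy]-2H-chromen-6-yl}acetic acid | OC(=O)Cc1ccc2c(C=CC(C)(C)O2)c1O[Si](C(C)C)(C(C)C)C(C)C | intermediate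
10 | (4S)-4-benzyl-1,3-oxazolidin-2-one | O=C1N[C@@H](Cc2ccccc2)CO1 | starting material
11 | {2,2-dimethyl-5-[(triisopropylsilyl)oxy]-2H-chromen-6-yl}acetic pivalic anhydride | CC(C)(C)C(=O)OC(=O)Cc1ccc2c(C=CC(C)(C)O2)c1O[Si](C(C)C)(C(C)C)C(C)C | intermediate
12 | (4S)-4-benzyl-3-({2,2-dimethyl-5-[(triisopropylsilyl)oxy]-2H-chromen-6-yl}acetyl)-1,3-oxazolidin-2-one | O=C1OC[C@H](Cc2ccccc2)N1C(=O)Cc1ccc2c(C=CC(C)(C)O2)c1O[Si](C(C)C)(C(C)C)C(C)C | intermediate
13 | (4S)-4-benzyl-3-({(3R,4R)-3,4-epoxy-2,2-dimethyl-5-[(triisopropylsilyl)oxy]-3,4-dihydro-2H-chromen-6-yl}acetyl)-1,3-oxazolidin-2-one | O=C1OC[C@H](Cc2ccccc2)N1C(=O)Cc1ccc2c([C@H]3O[C@H]3C(C)(C)O2)c1O[Si](C(C)C)(C(C)C)C(C)C | intermediate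
14 | (4S)-4-benzyl-3-({(3R)-3-hydroxy-2,2-dimethyl-5-[(triisopropylsilyl)oxy]-3,4-dihydro-2H-chromen-6-yl}acetyl)-1,3-oxazolidin-2-one | O=C1OC[C@H](Cc2ccccc2)N1C(=O)Cc1ccc2c(C[C@@H](O)C(C)(C)O2)c1O[Si](C(C)C)(C(C)C)C(C)C | intermediate
15 | (4S)-4-benzyl-3-({(3R)-3-[(tert-butyldimethylsilyl)oxy]-2,2-dimethyl-5-[(triisopropylsilyl)oxy]-3,4-dihydro-2H-chromen-6-yl}acetyl)-1,3-oxazolidin-2-one (ring D imide) | O=C1OC[C@H](Cc2ccccc2)N1C(=O)Cc1ccc2c(C[C@@H](O[Si](C)(C)C(C)(C)C)C(C)(C)O2)c1O[Si](C(C)C)(C(C)C)C(C)C | intermediate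
16 | (Z)-O-dibutylboryl enolate of 15 | O=C1OC[C@H](Cc2ccccc2)N1/C(OB(CCCC)CCCC)=C/c1ccc2c(C[C@@H](O[Si](C)(C)C(C)(C)C)C(C)(C)O2)c1O[Si](C(C)C)(C(C)C)C(C)C | intermediate
17 | O-dibutylboryl aldolate of 18 (2S,3S) | O=C1OC[C@H](Cc2ccccc2)N1C(=O)[C@H]([C@H](OB(CCCC)CCCC)c1ccc2OC(C)(C)C=Cc2c1OCC=C)c1ccc2c(C[C@@H](O[Si](C)(C)C(C)(C)C)C(C)(C)O2)c1O[Si](C(C)C)(C(C)C)C(C)C | intermediate
18 | (4S)-4-benzyl-3-[(2S,3S)-2-{(3R)-3-[(tert-butyldimethylsilyl)oxy]-2,2-dimethyl-5-[(triisopropylsilyl)oxy]-3,4-dihydro-2H-chromen-6-yl}-3-hydroxy-3-[2,2-dimethyl-5-(prop-2-en-1-yloxy)-2H-chromen-6-yl]propanoyl]-1,3-oxazolidin-2-one | O=C1OC[C@H](Cc2ccccc2)N1C(=O)[C@H]([C@H](O)c1ccc2OC(C)(C)C=Cc2c1OCC=C)c1ccc2c(C[C@@H](O[Si](C)(C)C(C)(C)C)C(C)(C)O2)c1O[Si](C(C)C)(C(C)C)C(C)C | intermediate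
19 | (1S,2R)-2-{(3R)-3-[(tert-butyldimethylsilyl)oxy]-2,2-dimethyl-5-[(triisopropylsilyl)oxy]-3,4-dihydro-2H-chromen-6-yl}-1-[2,2-dimethyl-5-(prop-2-en-1-yloxy)-2H-chromen-6-yl]propane-1,3-diol | OC[C@H]([C@H](O)c1ccc2OC(C)(C)C=Cc2c1OCC=C)c1ccc2c(C[C@@H](O[Si](C)(C)C(C)(C)C)C(C)(C)O2)c1O[Si](C(C)C)(C(C)C)C(C)C | intermediate
20 | (1S,2R)-2-{(3R)-3-[(tert-butyldimethylsilyl)oxy]-2,2-dimethyl-5-[(triisopropylsilyl)oxy]-3,4-dihydro-2H-chromen-6-yl}-1-(5-hydroxy-2,2-dimethyl-2H-chromen-6-yl)propane-1,3-diol | OC[C@H]([C@H](O)c1ccc2OC(C)(C)C=Cc2c1O)c1ccc2c(C[C@@H](O[Si](C)(C)C(C)(C)C)C(C)(C)O2)c1O[Si](C(C)C)(C(C)C)C(C)C | intermediate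
21 | (3R,4S)-3-{(3R)-3-[(tert-butyldimethylsilyl)oxy]-2,2-dimethyl-5-[(triisopropylsilyl)oxy]-3,4-dihydro-2H-chromen-6-yl}-8,8-dimethyl-3,4-dihydro-2H,8H-pyrano[2,3-f]chromen-4-ol (trans-isoflavan-4-ol) | O[C@@H]1c2ccc3OC(C)(C)C=Cc3c2OC[C@H]1c1ccc2c(C[C@@H](O[Si](C)(C)C(C)(C)C)C(C)(C)O2)c1O[Si](C(C)C)(C(C)C)C(C)C | intermediate
22 | (3R,4S)-3-[(3R)-3,5-dihydroxy-2,2-dimethyl-3,4-dihydro-2H-chromen-6-yl]-8,8-dimethyl-3,4-dihydro-2H,8H-pyrano[2,3-f]chromen-4-ol | O[C@@H]1c2ccc3OC(C)(C)C=Cc3c2OC[C@H]1c1ccc2c(C[C@@H](O)C(C)(C)O2)c1O | intermediate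
23 | CNP0126417.1: (6aR,11aR)-cis-pterocarpan with a 2,2-dimethyl-2H-pyran fused at C3–C4 of ring A (oxygen on C3) and a (3R)-3-hydroxy-2,2-dimethyl-3,4-dihydro-2H-pyran fused at C9–C10 of ring D (oxygen on C9) | CC1(C)C=Cc2c(ccc3c2OC[C@H]2c4ccc5c(c4O[C@@H]32)C[C@@H](O)C(C)(C)O5)O1 | target

## Step count and risks

Total steps: 16.
Longest linear sequence: 15 steps (1 → 4 → 6 → 7 → 8 → 9 → 12 → 13 → 14 → 15 → 18 → 19 → 20 → 21 → 22 → 23). The ring A branch 4 → 5 is one extra step that joins at step 11.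

The three steps most likely to fail:

Step 8. The bulky silyloxy group sits next to the alkene and may lower the enantioselectivity of the epoxidation, so the C3 carbinol could come out impure. The fallback sets out from 14 (material of insufficient purity at C3, or the C3 mixture obtained by plain mCPBA epoxidation of 12 followed by step 9). Dess–Martin periodinane in CH2Cl2 oxidises the carbinol to (4S)-4-benzyl-3-({2,2-dimethyl-3-oxo-5-[(triisopropylsilyl)oxy]-3,4-dihydro-2H-chromen-6-yl}acetyl)-1,3-oxazolidin-2-one F1. (S)-2-Methyl-CBS-oxazaborolidine (10 mol%) with BH3·SMe2 in THF at −20 °C then reduces this ketone, with the quaternary C2 as the large group and the benzylic CH2 as the small one. That delivers the (3R)-alcohol, so the fallback comes back to the route at 14 and continues with step 10.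

Step 11. The aldehyde is electron-rich and the enolate is stabilised, so facial selectivity may be modest and the α-aryl centre can erode by retro-aldol. The fallback moves stereocontrol to a reduction with dynamic kinetic resolution. It sets out from 21, taken together with whatever C3/C4 stereoisomers an unselective aldol carries through steps 12 to 14. Dess–Martin periodinane gives the isoflavanone 3-{(3R)-3-[(tert-butyldimethylsilyl)oxy]-2,2-dimethyl-5-[(triisopropylsilyl)oxy]-3,4-dihydro-2H-chromen-6-yl}-8,8-dimethyl-2,3-dihydro-4H,8H-pyrano[2,3-f]chromen-4-one F2, whose C3 epimerises freely. Asymmetric transfer hydrogenation with RuCl(p-cymene)[(R,R)-TsDPEN] (2 mol%) in HCO2H/Et3N (5:2) and EtOAc at 40 °C reduces the rapidly equilibrating ketone to the cis-isoflavan-4-ol, the (3R,4R) diastereomer of 21 F3. TBAF as in step 15 gives the (3R,4R) diastereomer of 22 F4, and the acid of step 16 closes ring C, so the fallback comes back to the route at 23.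

Step 14. The ortho-hydroxybenzylic alcohol of 20 can be activated under Mitsunobu conditions and lose water to an ortho-quinone methide instead of cyclising. The fallback sets out from 19 and replaces the Mitsunobu reaction with a Williamson closure. TsCl (1.1 equiv) in pyridine at 0 °C sulfonylates only the primary hydroxyl to give (2R,3S)-2-{(3R)-3-[(tert-butyldimethylsilyl)oxy]-2,2-dimethyl-5-[(triisopropylsilyl)oxy]-3,4-dihydro-2H-chromen-6-yl}-3-hydroxy-3-[2,2-dimethyl-5-(prop-2-en-1-yloxy)-2H-chromen-6-yl]propyl 4-methylbenzenesulfonate F5. Pd(PPh3)4 (5 mol%) with K2CO3 in MeOH at rt then removes the allyl group, and the phenoxide displaces the tosylate in a 6-exo SN2 closure of ring B, so the fallback comes back to the route at 21.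

## Further compounds

F1 | step 8 | (4S)-4-benzyl-3-({2,2-dimethyl-3-oxo-5-[(triisopropylsilyl)oxy]-3,4-dihydro-2H-chromen-6-yl}acetyl)-1,3-oxazolidin-2-one | O=C1OC[C@H](Cc2ccccc2)N1C(=O)Cc1ccc2c(CC(=O)C(C)(C)O2)c1O[Si](C(C)C)(C(C)C)C(C)C
F2 | step 11 | 3-{(3R)-3-[(tert-butyldimethylsilyl)oxy]-2,2-dimethyl-5-[(triisopropylsilyl)oxy]-3,4-dihydro-2H-chromen-6-yl}-8,8-dimethyl-2,3-dihydro-4H,8H-pyrano[2,3-f]chromen-4-one (C3 epimerisable) | O=C1c2ccc3OC(C)(C)C=Cc3c2OCC1c1ccc2c(C[C@@H](O[Si](C)(C)C(C)(C)C)C(C)(C)O2)c1O[Si](C(C)C)(C(C)C)C(C)C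
F3 | step 11 | (3R,4R)-3-{(3R)-3-[(tert-butyldimethylsilyl)oxy]-2,2-dimethyl-5-[(triisopropylsilyl)oxy]-3,4-dihydro-2H-chromen-6-yl}-8,8-dimethyl-3,4-dihydro-2H,8H-pyrano[2,3-f]chromen-4-ol (cis-isoflavan-4-ol) | O[C@H]1c2ccc3OC(C)(C)C=Cc3c2OC[C@H]1c1ccc2c(C[C@@H](O[Si](C)(C)C(C)(C)C)C(C)(C)O2)c1O[Si](C(C)C)(C(C)C)C(C)C
F4 | step 11 | (3R,4R)-3-[(3R)-3,5-dihydroxy-2,2-dimethyl-3,4-dihydro-2H-chromen-6-yl]-8,8-dimethyl-3,4-dihydro-2H,8H-pyrano[2,3-f]chromen-4-ol | O[C@H]1c2ccc3OC(C)(C)C=Cc3c2OC[C@H]1c1ccc2c(C[C@@H](O)C(C)(C)O2)c1O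
F5 | step 14 | (2R,3S)-2-{(3R)-3-[(tert-butyldimethylsilyl)oxy]-2,2-dimethyl-5-[(triisopropylsilyl)oxy]-3,4-dihydro-2H-chromen-6-yl}-3-hydroxy-3-[2,2-dimethyl-5-(prop-2-en-1-yloxy)-2H-chromen-6-yl]propyl 4-methylbenzenesulfonate | Cc1ccc(cc1)S(=O)(=O)OC[C@H]([C@H](O)c1ccc2OC(C)(C)C=Cc2c1OCC=C)c1ccc2c(C[C@@H](O[Si](C)(C)C(C)(C)C)C(C)(C)O2)c1O[Si](C(C)C)(C(C)C)C(C)C
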